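(The numbers in the tables come from a simulation from invented constants, noise included.)

The easy step comes first: I compare the earlier runs, which have nearly the same catalyst charge.

| setting | ochre | teal | green | amber | elm | alder | cedar | birch | oak |
|---|---|---|---|---|---|---|---|---|---|
| substrate | 0.020 M | 0.020 M | 0.020 M | 0.020 M | 0.020 M | 0.020 M | 0.020 M | 0.060 M | 0.012 M |
| partner | 0.021 M | 0.021 M | 0.021 M | 0.021 M | 0.0210 M | 0.0210 M | 0.0800 M | 0.0210 M | 0.0210 M |
| protic impurity | 0.28 mM | 0.55 mM | 0.79 mM | 1 mM | 0.250 mM | 1.00 mM | 1.00 mM | 0.250 mM | 0.500 mM |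
| free catalyst | 13 µM | 13 µM | 13 µM | 12 µM | 25 µM | 13 µM | 8.0 µM | 13 µM | 3.0 µM |
| remark | run made earlier | run made earlier | run made earlier | run made earlier |  |  |  |  |  |
| time |  |  |  |  | 2.0 min | 2.0 min | 2.0 min | 2.0 min | 2.0 min |

- ochre (time / s: product / %, substrate / %): 10.0: 1.9, 83.3; 30.0: 9.3, 64.4; 60.0: 20.0, 49.4; 80.0: 26.3, 43.4; 120: 36.0, 36.6
- teal (time / s: product / %, substrate / %): 25.0: 6.7, 68.4; 50.0: 16.2, 52.5; 80.0: 26.3, 43.1; 90.0: 29.1, 41.7; 120: 36.0, 36.8
- green (time / s: product / %, substrate / %): 25.0: 7.5, 68.4; 50.0: 16.8, 53.4; 80.0: 26.4, 43.5; 90.0: 29.2, 40.9; 120: 35.6, 36.5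
- amber (time / s: product / %, substrate / %): 10.0: 1.6, 84.4; 30.0: 7.8, 66.0; 60.0: 18.1, 51.5; 80.0: 24.1, 46.4; 120: 32.9, 39.0

(scatter of a reading: 0.3 percentage points)

- ranking by amount of product, in percent of the substrate charged, from high to low, at 2.0 min (elm / alder / cedar / birch / oak)
- the amount of product, in percent of the substrate charged of the flask you put first, at 2.0 min
- the amount of product, in percent of the substrate charged of the flask you put last, at 2.0 min

- what was read earlier has a scatter of 0.3 percentage points, one standard deviation

Ochre, teal and green carry 0.28 mM, 0.55 mM and 0.79 mM of protic impurity, yet they give 36.0%, 36.0% and 35.6% of product at 120 s, so I leave the impurity out of my reckoning.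

Substrate lost runs ahead of product, so a pool stands between them. But product made per unit of pool falls in ochre, from 0.01800 s⁻¹ over the first two readings to 0.008406 s⁻¹ over the last two. I read this, as a guess, as first-order loss of working catalyst, with a rate constant of 0.009522 s⁻¹ and a half-life of 72.8 s.

So a plain Selwyn clock of charge times time runs too fast. Ochre's surviving fraction, integrated to 120 s, is worth 71.5 s, and oak gets 16.5 s: its working time, meaning c(free catalyst) over ochre's, multiplied by that integral. I expect equal working time to give equal percent product while partner lasts, and I assume this across the substrate and partner charges of the new flasks, which no earlier run varied.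

Ochre reaches oak's working time at 18.0 s, and interpolation gives oak 4.84%. Cedar's 44.0 s gives 18.9%. Alder repeats ochre, about 36.0%. Birch has alder's working time, but if each product takes one partner, its partner allows at most 35.0%, so I place it below alder and, taking it to come near that ceiling, above cedar. Elm's 138 s lies beyond ochre, so I continue ochre's last first-order fall of unconverted material and get 64.9%.

The forecast ranks elm > cedar > alder > birch > oak, with 53% (47% to 72%) first and 5.5% (3.5% to 8%) last, holding that “Time therefore scales with catalyst”, whereas I put cedar below alder and birch.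

The flasks give elm > alder > birch > cedar > oak: elm 64.0%, alder 35.5%, birch 26.4%, cedar 21.7%, oak 4.50%.

    partner + protic impurity → quenched reagent (k = 8.30 L mol⁻¹ s⁻¹)
    partner + catalyst intermediate → free catalyst + product (k = 3700 L mol⁻¹ s⁻¹)
    free catalyst → spent catalyst (k = 0.00970 s⁻¹)
    substrate + free catalyst ⇌ free catalyst + open intermediate (K = 1.80, k = 1600 L mol⁻¹ s⁻¹)
    free catalyst + open intermediate ⇌ catalyst intermediate (K = 490 L mol⁻¹, k = 1800 L mol⁻¹ s⁻¹)

At 2.00 min oak holds 67.3% of its catalyst as spent catalyst, 30.8% as free catalyst and 1.87% as catalyst intermediate, and taking away that decay lifts oak's product from 4.50% to 10.3%. The neighbour of oak with 7.5 × 10⁻⁷ M of free catalyst has a quarter of oak's 16.5 s, namely 4.13 s. That lies before ochre's first reading, where I let product grow as the square of working time, which gives 0.356%; that neighbour flask gives 0.356%.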